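Remark on the chemistry: stannane 18 is taken as a purchasable reagent. Compounds 5, 15 and 16 are racemic, and their single stereocentre disappears before the achiral target is reached. No correction to the structures was needed.

## Structural features

The target 20 is built on a fully substituted benzene (ring C) that carries four methoxy groups and two indol-3-yl groups para to each other. Indole A has no further substituent; indole B carries a prenyl (3-methylbut-2-enyl) chain at C5. Numbering ring C from the carbon bonded to indole A, the methoxy groups sit at C2, C3, C5 and C6 and indole B at C4, so each aryl–indolyl bond starts from a carbon flanked by two methoxy groups. There is no stereocentre, and the two hindered biaryl axes carry no stereochemical information, so nothing has to be controlled there. The fragile parts are the trisubstituted alkene of the prenyl chain (acids, boranes, osmium and other oxidants), the two N–H indoles with free C2 positions (acid, electrophiles, oxidants) and the electron-rich ring C (one-electron oxidants, ether-cleaving Lewis acids). The real difficulty is twofold: two C–C bonds must be made at the most crowded positions of ring C, and two indoles that differ only by a remote prenyl group must be introduced one at a time on a core that is symmetrical at the outset. The key step uses the fact that indole A has hydrogen at C2 and is bonded through C3 to C1 of ring C. C2 and C3 of indole A therefore map onto the carbonyl carbon and the α-carbon of an arylacetaldehyde whose aryl group is ring C, and the pyrrole ring can be closed without the crowded C1 ever being a reaction site.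

## Logic of the disconnections

From 20 the N–Si bond of 19 is restored, and then the bond between C5 of indole B and the allylic CH2 is cut, giving 17 and 18. The cut is placed here because the prenyl alkene would not survive the acid that closes indole A or the borane that creates indole B, so it must arrive last. The gain is that every earlier intermediate is free of the alkene and the difference between the two indoles is reduced to one bromine atom. The forward step must deliver the allyl unit through its unsubstituted terminus and tolerate a free indole N–H.

From 17 no skeletal bond is cut. The aromatic pyrrole ring of indole B is traced back through 16 to the hydroxy lactam 15, in which C2 is a carbonyl carbon and C3 a tertiary carbinol carbon. This turns the crowded biaryl carbon into one that can be made by carbonyl addition. The forward reduction must stop at the indole and leave the C–Br and N–Si bonds alone.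

In 15 the bond between C4 of ring C and C3 of the future indole B is cut, giving the nucleophile 13 (from 11) and the electrophile 14 (from 12). The hindered aryl–heteroaryl bond is thus formed by an uncatalysed addition to a ketone, and 12 brings the whole of indole B, with its halogen marker, in one purchasable piece. The forward step needs selective metalation of the single ring C hydrogen of 11 and an electrophile with no acidic N–H, which is why 12 is first converted into 14.

From 11 the N–Si bond is removed, giving 9 through 10. The silyl group is there only to take away the acidic N–H of indole A and to screen its C2–H from the base. It costs one step, since its removal is merged with the last operation.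

In 9 the bonds C3–C3a and N1–C2 of indole A are cut, which leads through 8 to 6 and 7. This removes a ring and reduces the first aryl–indole problem to an aldehyde and a symmetrical hydrazine, with ring C reduced to a substituent on the aldehyde α-carbon. The forward step needs an acid mild enough to spare the methyl ethers and to avoid self-condensation of 6 and migration of the aryl group on the indole.

In 6 the carbonyl group is traced back through 5 to the terminal alkene of 4, with loss of one carbon. The alkene is a stable carrier of the sensitive aldehyde. The cleavage must not touch the electron-rich ring, and 6 must be used as soon as it is made.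

In 4 the aryl–CH2 bond is cut, giving 3 and 2, and 3 comes from 1 by removal of a ring hydrogen. Because 1 is symmetrical and each hydrogen lies between two methoxy groups, there is no regiochemical question. The only demand is that metalation stops after one position.

## Other disconnections considered

Alternative 1: Here ring C itself is cut, at the bond between the hydroxyl-bearing carbon next to indole B and the neighbouring methoxy-bearing carbon (C5–C6 in the numbering above). This leads back to the four-membered ring compound A1, 4-hydroxy-3-methoxy-4-[2-methoxy-1-(1-triisopropylsilylindol-3-yl)ethenyl]-2-(5-prenyl-1-triisopropylsilylindol-3-yl)cyclobut-2-en-1-one. In the forward direction A1 would be heated in toluene. Four-electron ring opening would give a dienylketene, and six-electron electrocyclisation with tautomerisation would then give the hydroquinone A2, 3,6-dimethoxy-2-(1-triisopropylsilylindol-3-yl)-5-(5-prenyl-1-triisopropylsilylindol-3-yl)benzene-1,4-diol.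

- In its favour: ring C is assembled with both indoles in place, so no bond has to be made at a crowded aromatic carbon. The para relationship of the indoles follows from the order of two additions to a squaric ester. The conditions are neutral, so the prenyl group can be present from the start; on this point the alternative is better than the chosen plan, which has to hold the prenyl group back.
- Against it here: the alkenyl nucleophile needed for A1 has no simple source. The ring opening must turn the hydroxyl group outwards for the ketene to reach the alkene. A2 is an oxidation-prone hydroquinone that still needs two O-methylations and two desilylations. The prenylated indole nucleophile has to be made separately.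
- Comparison: in structure the alternative solves the whole core at once, while the chosen plan adds one indole at a time. In mechanism both key steps are pericyclic and free of metal catalysis at the hindered positions, and they are equal on that count. In step economy the chosen plan should be clearly shorter, because A1 alone requires three separately prepared organometallic partners.

Alternative 2: The bond between C1 of ring C and C3 of indole A is cut, with the two halves held together by an ester. The precursor is A3, 2,4,5-trimethoxyphenyl 3-bromo-1-tosylindole-2-carboxylate. Under Pd(OAc)2, PCy3 and K2CO3 it would cyclise by C–H arylation ortho to the ester oxygen to the lactone A4, 1,2,4-trimethoxy-7-tosylchromeno[3,4-b]indol-6(7H)-one.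

- In its favour: the tether makes the arylation intramolecular, which should overcome the crowding at a carbon flanked by two oxygens. Only one ortho C–H is available, so the regiochemistry is as certain as in the chosen plan. It also avoids the labile aldehyde, the hydrazine and the osmium reagent, and is better on that count.
- Against it here: the tether has to be taken out again. Lactone opening, decarboxylation of the indole-2-carboxylic acid, O-methylation of the freed phenol and removal of the sulfonyl group are needed before A4 becomes 9. The aryl ester of A3 is also exposed to carbonate base at high temperature.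
- Comparison: both plans address the same bond environment and both suit a prenyl-free stage. The alternative needs palladium to reach the crowded carbon, whereas the chosen plan needs no reagent there. The chosen plan reaches 9 in three steps from 1, so it is better on step economy.

Alternative 3: The same two bonds are cut as in the chosen key step, but in indole B (C3–C3a and N1–C2). The partners are A5, 2-iodo-4-prenylaniline, and A6, 3-[2,3,5,6-tetramethoxy-4-(trimethylsilylethynyl)phenyl]-1-(triisopropylsilyl)indole. Under Pd(OAc)2, LiCl and K2CO3 they would give A7, 3-[2,3,5,6-tetramethoxy-4-(1-triisopropylsilylindol-3-yl)phenyl]-5-prenyl-2-trimethylsilyl-1H-indole.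

- In its favour: it is convergent, the prenyl group is already on A5, and the bulky silyl group should steer the alkyne insertion so that ring C ends at C3. No tin reagent and no hydride reduction are needed, and on these points it is better than steps 5 to 7 of the chosen plan. It does not compete with the chosen key step but could follow it, since A6 could be reached from 13.
- Against it here: A5 is not a stock compound, and its preparation requires iodination next to an amine in the presence of a nucleophilic alkene. A6 needs an alkynylation at a position flanked by two methoxy groups. The insertion of so hindered and electron-rich an alkyne is likely to be slow. A7 still needs removal of two silyl groups.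
- Comparison: in structure it leaves the attachment of indole A to another method, so it is no substitute for the chosen key step. In mechanism it relies on carbopalladation at the crowded alkyne, where the chosen plan uses a plain carbonyl addition. From 11 it would take four steps plus those for A5, against three in the chosen plan.

Key step: step 3

## Route

Step 1
Reactants: 1 1,2,4,5-tetramethoxybenzene; 2 allyl bromide
Product: 4 3-allyl-1,2,4,5-tetramethoxybenzene, via (2,3,5,6-tetramethoxyphenyl)lithium 3 (not isolated)
Conditions: n-BuLi (1.05 equiv), TMEDA, THF, 0 °C to rt; then CuBr·SMe2 (10 mol%), 2, −78 °C to rt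
Reagents that add atoms: none
Why: Directed ortho-lithiation: each ring hydrogen of 1 lies between two methoxy groups and 1 is symmetrical, so one equivalent of base should give 3 as a single species. Copper-catalysed allylation of the aryllithium with 2 then forms the aryl–CH2 bond, the copper suppressing lithium–bromine exchange.

Step 2
Reactants: 4 3-allyl-1,2,4,5-tetramethoxybenzene
Product: 6 (2,3,5,6-tetramethoxyphenyl)acetaldehyde, via diol 5 (not isolated)
Conditions: K2OsO4·2H2O (2 mol%), NaIO4 (4 equiv), 2,6-lutidine, dioxane–H2O 3:1, rt; crude product taken directly into step 3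
Reagents that add atoms: sodium periodate, [Na+].[O-]I(=O)(=O)=O (terminal oxidant; its oxygen reaches the product through the osmium catalyst K2OsO4·2H2O, O.O.[K+].[K+].[O-][Os](=O)(=O)[O-])
Why: Lemieux–Johnson oxidation: the terminal alkene is dihydroxylated by catalytic osmium to diol 5, which periodate cleaves in the same flask to 6 and formaldehyde. Periodate should leave the aryl methyl ethers alone, and 2,6-lutidine buffers the medium; 6 is not stored because arylacetaldehydes self-condense.

Step 3
Reactants: 6 (2,3,5,6-tetramethoxyphenyl)acetaldehyde; 7 phenylhydrazine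
Product: 9 3-(2,3,5,6-tetramethoxyphenyl)-1H-indole, via hydrazone 8 (not isolated)
Conditions: 7 (1.05 equiv), EtOH, rt; then ZnCl2 (2 equiv), EtOH, 80 °C
Reagents that add atoms: none
Why: Fischer indole synthesis. Condensation of 6 with 7 gives hydrazone 8, which ZnCl2 tautomerises to the ene-hydrazine; a [3,3]-sigmatropic shift then joins the former aldehyde α-carbon to an ortho carbon of the N-phenyl ring (C3–C3a) as the N–N bond breaks. Rearomatisation gives an ortho-aminophenyl imine, whose aniline nitrogen attacks the activated imine carbon in a 5-exo-trig closure (N1–C2) of the pyrrole ring, and loss of ammonia aromatises the ring to 9. The closest known reaction type is the ZnCl2-mediated cyclisation of arylacetaldehyde phenylhydrazones to 3-arylindoles. No stereocentre is formed. Regiochemistry needs no outside control: 6 has one enolisable carbon and 7 has two equivalent ortho positions, so only the 3-aryl, 2-unsubstituted indole can arise. Ring C travels on the migrating α-carbon as a spectator, so its two flanking methoxy groups never have to admit a reagent. The mild Lewis acid in ethanol is chosen to spare the methyl ethers and to avoid acid-promoted migration of the electron-rich aryl group from C3 to C2, and the step is run before any prenyl group exists.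

Step 4
Reactants: 9 3-(2,3,5,6-tetramethoxyphenyl)-1H-indole
Product: 11 3-(2,3,5,6-tetramethoxyphenyl)-1-(triisopropylsilyl)indole, via sodium indolide 10 (not isolated)
Conditions: NaH, THF, 0 °C; then TIPSCl, 0 °C to rt
Reagents that add atoms: chlorotriisopropylsilane (TIPSCl), CC(C)[Si](Cl)(C(C)C)C(C)C
Why: N-silylation of an indole anion: NaH removes the only acidic hydrogen and the sodium indolide 10 is silylated on nitrogen. The bulky silyl group removes the N–H before the second lithiation and screens indole C2–H from the base.

Step 5
Reactants: 11 3-(2,3,5,6-tetramethoxyphenyl)-1-(triisopropylsilyl)indole; 12 5-bromoisatin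
Product: 15 5-bromo-3-hydroxy-3-[2,3,5,6-tetramethoxy-4-(1-triisopropylsilylindol-3-yl)phenyl]indolin-2-one (racemic), via aryllithium 13 (not isolated), via sodium 5-bromoisatinate 14 (not isolated)
Conditions: 11, n-BuLi (1.1 equiv), TMEDA, THF, 0 °C; separately 12, NaH (1.05 equiv), THF, 0 °C; 13 added to 14 at −78 °C, then to 0 °C; aq NH4Cl
Reagents that add atoms: none
Why: Directed ortho-lithiation followed by 1,2-addition of an aryllithium to a ketone: the last ring C hydrogen of 11 lies between two methoxy groups and should be removed selectively. Compound 12 is deprotonated beforehand to 14 so that no N–H quenches 13, and the C3 ketone of 14 is far more electrophilic than its amide carbonyl. At −78 °C carbonyl addition should outrun lithium–bromine exchange; the new stereocentre forms as a racemate and is destroyed in step 6.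

Step 6
Reactants: 15 5-bromo-3-hydroxy-3-[2,3,5,6-tetramethoxy-4-(1-triisopropylsilylindol-3-yl)phenyl]indolin-2-one
Product: 17 5-bromo-3-[2,3,5,6-tetramethoxy-4-(1-triisopropylsilylindol-3-yl)phenyl]-1H-indole, via indolin-3-ol 16 (not isolated)
Conditions: BH3·THF (5 equiv), THF, 0 °C to 50 °C; MeOH; then 1 M HCl, rt, brief
Reagents that add atoms: none
Why: Borane reduction of a 3-hydroxyoxindole to an indole: the lactam carbonyl is reduced to CH2, giving indolin-3-ol 16, whose tertiary benzylic hydroxyl is lost as water on the mildly acidic work-up with aromatisation. Borane is preferred to LiAlH4 because it leaves the aryl bromide alone, and the step precedes the prenylation because borane would hydroborate that alkene.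

Step 7
Reactants: 17 5-bromo-3-[2,3,5,6-tetramethoxy-4-(1-triisopropylsilylindol-3-yl)phenyl]-1H-indole; 18 tributyl(3-methylbut-2-enyl)stannane
Product: 20 3-[2,3,5,6-tetramethoxy-4-(1H-indol-3-yl)phenyl]-5-(3-methylbut-2-enyl)-1H-indole, via N-silyl prenylindole 19 (not isolated)
Conditions: Pd(PPh3)4 (5 mol%), 18 (1.3 equiv), DMF, 100 °C; then TBAF (3 equiv), THF, rt
Reagents that add atoms: none
Why: Stille coupling of the aryl bromide with the allylic stannane 18 (oxidative addition to zerovalent palladium, transmetalation, reductive elimination at the less hindered allyl terminus) should give the linear prenyl arene 19, and the free N–H is tolerated. Fluoride then cleaves the N–Si bond in the same flask and converts the tin halide into insoluble Bu3SnF, which eases purification.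

## Compound list

1 | 1,2,4,5-tetramethoxybenzene | COc1cc(OC)c(OC)cc1OC | starting material
2 | allyl bromide | C=CCBr | starting material
3 | (2,3,5,6-tetramethoxyphenyl)lithium (formed in the flask) | [Li]c1c(OC)c(OC)cc(OC)c1OC | intermediate
4 | 3-allyl-1,2,4,5-tetramethoxybenzene | C=CCc1c(OC)c(OC)cc(OC)c1OC | intermediate
5 | 3-(2,3,5,6-tetramethoxyphenyl)propane-1,2-diol, racemic (formed in the flask) | OCC(O)Cc1c(OC)c(OC)cc(OC)c1OC | intermediate
6 | (2,3,5,6-tetramethoxyphenyl)acetaldehyde | O=CCc1c(OC)c(OC)cc(OC)c1OC | intermediate
7 | phenylhydrazine | NNc1ccccc1 | starting material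
8 | (2,3,5,6-tetramethoxyphenyl)acetaldehyde phenylhydrazone, E shown, either geometry serves (formed in the flask) | COc1cc(OC)c(OC)c(C/C=N/Nc2ccccc2)c1OC | intermediate
9 | 3-(2,3,5,6-tetramethoxyphenyl)-1H-indole | COc1cc(OC)c(OC)c(-c2c[nH]c3ccccc23)c1OC | intermediate
10 | sodium 3-(2,3,5,6-tetramethoxyphenyl)indol-1-ide (formed in the flask) | [Na+].COc1cc(OC)c(OC)c(-c2c[n-]c3ccccc23)c1OC | intermediate
11 | 3-(2,3,5,6-tetramethoxyphenyl)-1-(triisopropylsilyl)indole | COc1cc(OC)c(OC)c(-c2cn([Si](C(C)C)(C(C)C)C(C)C)c3ccccc23)c1OC | intermediate
12 | 5-bromoisatin | O=C1Nc2ccc(Br)cc2C1=O | starting material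
13 | [2,3,5,6-tetramethoxy-4-(1-triisopropylsilylindol-3-yl)phenyl]lithium (formed in the flask) | [Li]c1c(OC)c(OC)c(-c2cn([Si](C(C)C)(C(C)C)C(C)C)c3ccccc23)c(OC)c1OC | intermediate
14 | sodium 5-bromoisatin-1-ide (formed in the flask) | [Na+].O=C1[N-]c2ccc(Br)cc2C1=O | intermediate
15 | 5-bromo-3-hydroxy-3-[2,3,5,6-tetramethoxy-4-(1-triisopropylsilylindol-3-yl)phenyl]indolin-2-one, racemic | COc1c(OC)c(C2(O)C(=O)Nc3ccc(Br)cc32)c(OC)c(OC)c1-c1cn([Si](C(C)C)(C(C)C)C(C)C)c2ccccc12 | intermediate
16 | 5-bromo-3-[2,3,5,6-tetramethoxy-4-(1-triisopropylsilylindol-3-yl)phenyl]indolin-3-ol, racemic (formed in the flask) | COc1c(OC)c(C2(O)CNc3ccc(Br)cc32)c(OC)c(OC)c1-c1cn([Si](C(C)C)(C(C)C)C(C)C)c2ccccc12 | intermediate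
17 | 5-bromo-3-[2,3,5,6-tetramethoxy-4-(1-triisopropylsilylindol-3-yl)phenyl]-1H-indole | COc1c(OC)c(-c2c[nH]c3ccc(Br)cc23)c(OC)c(OC)c1-c1cn([Si](C(C)C)(C(C)C)C(C)C)c2ccccc12 | intermediate
18 | tributyl(3-methylbut-2-enyl)stannane | CCCC[Sn](CCCC)(CCCC)CC=C(C)C | starting material
19 | 5-(3-methylbut-2-enyl)-3-[2,3,5,6-tetramethoxy-4-(1-triisopropylsilylindol-3-yl)phenyl]-1H-indole (formed in the flask) | COc1c(OC)c(-c2c[nH]c3ccc(CC=C(C)C)cc23)c(OC)c(OC)c1-c1cn([Si](C(C)C)(C(C)C)C(C)C)c2ccccc12 | intermediate
20 | 3-[2,3,5,6-tetramethoxy-4-(1H-indol-3-yl)phenyl]-5-(3-methylbut-2-enyl)-1H-indole (CNP0306547.0) | COc1c(OC)c(-c2c[nH]c3ccc(CC=C(C)C)cc23)c(OC)c(OC)c1-c1c[nH]c2ccccc12 | target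

## Step count and least certain steps

Total step count: 7. Longest linear sequence: 7 steps (1 to 20).

Step 3 (key step). The most likely failures are self-condensation of the enolisable aldehyde before it is captured as the hydrazone, and acid-promoted 1,2-shift of the electron-rich aryl group from C3 to C2 once the indole has formed. The second is known for 3-arylindoles under forcing acid. The fallback gives up the ring closure and brings indole A in as a preformed ring. It sets out from 3, which is added at −78 °C to sodium isatin-1-ide F1 (from isatin and NaH in THF) to give 3-hydroxy-3-(2,3,5,6-tetramethoxyphenyl)indolin-2-one F2. Reduction of F2 with BH3·THF and mildly acidic work-up returns to the route at 9.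

Step 5. Lithium–bromine exchange between 13 and the aryl bromide of 14 could compete with carbonyl addition. The sparingly soluble salt 14 may react incompletely, and any residual N–H would protonate 13. The fallback builds indole B by a second Fischer cyclisation. It sets out from 13, which is allylated with 2 (CuBr·SMe2 catalysis) to 3-(4-allyl-2,3,5,6-tetramethoxyphenyl)-1-(triisopropylsilyl)indole F3. Lemieux–Johnson cleavage passes through 3-[2,3,5,6-tetramethoxy-4-(1-triisopropylsilylindol-3-yl)phenyl]propane-1,2-diol F4 to [2,3,5,6-tetramethoxy-4-(1-triisopropylsilylindol-3-yl)phenyl]acetaldehyde F5; the terminal alkene should react well before the hindered, silyl-screened indole double bond. Condensation with 4-bromophenylhydrazine gives the 4-bromophenylhydrazone F6, and ZnCl2 in ethanol cyclises it, returning to the route at 17.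

Step 7. Allyl transfer through the substituted terminus would give the 1,1-dimethylallyl isomer. Reduction of the C–Br bond and slow oxidative addition into the electron-rich bromoindole are further risks. The fallback replaces the cross-coupling by a polar alkylation. It sets out from 17, which is deprotonated with NaH to the sodium indolide F7 and silylated with TIPSCl to 5-bromo-1-(triisopropylsilyl)-3-[2,3,5,6-tetramethoxy-4-(1-triisopropylsilylindol-3-yl)phenyl]indole F8. Bromine–lithium exchange with t-BuLi (2 equiv, THF, −78 °C) gives the 5-lithioindole F9, which with CuBr·SMe2 and prenyl bromide should give 5-(3-methylbut-2-enyl)-1-(triisopropylsilyl)-3-[2,3,5,6-tetramethoxy-4-(1-triisopropylsilylindol-3-yl)phenyl]indole F10. TBAF removes both silyl groups and returns to the route at 20.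

Step 6. The reduction may stall at the indolin-3-ol stage or run on to the indoline, and the acid needed to free the product from boron may loosen the N–Si bond. The fallback avoids the hydroxy lactam altogether. It sets out from 13, which is transmetalated with ZnCl2 to [2,3,5,6-tetramethoxy-4-(1-triisopropylsilylindol-3-yl)phenyl]zinc chloride F11. Negishi coupling with purchasable tert-butyl 5-bromo-3-iodoindole-1-carboxylate (Pd(OAc)2, SPhos, THF, 50 °C), selective for the C–I bond, gives tert-butyl 5-bromo-3-[2,3,5,6-tetramethoxy-4-(1-triisopropylsilylindol-3-yl)phenyl]indole-1-carboxylate F12. Thermolysis of the carbamate at about 180 °C returns to the route at 17.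

Step 2. Over-oxidation of the aldehyde, migration of the allyl double bond into conjugation before cleavage, and self-condensation of the product in the buffered medium are the likely losses. The fallback replaces alkene cleavage by a one-carbon homologation. It sets out from 3, which is formylated with DMF to 2,3,5,6-tetramethoxybenzaldehyde F13. Wittig reaction with the ylide from (methoxymethyl)triphenylphosphonium chloride and KOtBu gives 3-(2-methoxyethenyl)-1,2,4,5-tetramethoxybenzene F14. Hydrolysis of this enol ether with dilute aqueous acid in THF returns to the route at 6.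

## Further compounds

F1 | step 3 | sodium isatin-1-ide | [Na+].O=C1[N-]c2ccccc2C1=O
F2 | step 3 | 3-hydroxy-3-(2,3,5,6-tetramethoxyphenyl)indolin-2-one, racemic | COc1cc(OC)c(OC)c(C2(O)C(=O)Nc3ccccc32)c1OC
F3 | step 5 | 3-(4-allyl-2,3,5,6-tetramethoxyphenyl)-1-(triisopropylsilyl)indole | C=CCc1c(OC)c(OC)c(-c2cn([Si](C(C)C)(C(C)C)C(C)C)c3ccccc23)c(OC)c1OC
F4 | step 5 | 3-[2,3,5,6-tetramethoxy-4-(1-triisopropylsilylindol-3-yl)phenyl]propane-1,2-diol, racemic | OCC(O)Cc1c(OC)c(OC)c(-c2cn([Si](C(C)C)(C(C)C)C(C)C)c3ccccc23)c(OC)c1OC
F5 | step 5 | [2,3,5,6-tetramethoxy-4-(1-triisopropylsilylindol-3-yl)phenyl]acetaldehyde | O=CCc1c(OC)c(OC)c(-c2cn([Si](C(C)C)(C(C)C)C(C)C)c3ccccc23)c(OC)c1OC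
F6 | step 5 | [2,3,5,6-tetramethoxy-4-(1-triisopropylsilylindol-3-yl)phenyl]acetaldehyde 4-bromophenylhydrazone, E shown | Brc1ccc(N/N=C/Cc2c(OC)c(OC)c(-c3cn([Si](C(C)C)(C(C)C)C(C)C)c4ccccc34)c(OC)c2OC)cc1
F7 | step 7 | sodium 5-bromo-3-[2,3,5,6-tetramethoxy-4-(1-triisopropylsilylindol-3-yl)phenyl]indol-1-ide | [Na+].COc1c(OC)c(-c2c[n-]c3ccc(Br)cc23)c(OC)c(OC)c1-c1cn([Si](C(C)C)(C(C)C)C(C)C)c2ccccc12
F8 | step 7 | 5-bromo-1-(triisopropylsilyl)-3-[2,3,5,6-tetramethoxy-4-(1-triisopropylsilylindol-3-yl)phenyl]indole | COc1c(OC)c(-c2cn([Si](C(C)C)(C(C)C)C(C)C)c3ccc(Br)cc23)c(OC)c(OC)c1-c1cn([Si](C(C)C)(C(C)C)C(C)C)c2ccccc12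
F9 | step 7 | 5-lithio-1-(triisopropylsilyl)-3-[2,3,5,6-tetramethoxy-4-(1-triisopropylsilylindol-3-yl)phenyl]indole | COc1c(OC)c(-c2cn([Si](C(C)C)(C(C)C)C(C)C)c3ccc([Li])cc23)c(OC)c(OC)c1-c1cn([Si](C(C)C)(C(C)C)C(C)C)c2ccccc12
F10 | step 7 | 5-(3-methylbut-2-enyl)-1-(triisopropylsilyl)-3-[2,3,5,6-tetramethoxy-4-(1-triisopropylsilylindol-3-yl)phenyl]indole | COc1c(OC)c(-c2cn([Si](C(C)C)(C(C)C)C(C)C)c3ccc(CC=C(C)C)cc23)c(OC)c(OC)c1-c1cn([Si](C(C)C)(C(C)C)C(C)C)c2ccccc12
F11 | step 6 | [2,3,5,6-tetramethoxy-4-(1-triisopropylsilylindol-3-yl)phenyl]zinc chloride | Cl[Zn]c1c(OC)c(OC)c(-c2cn([Si](C(C)C)(C(C)C)C(C)C)c3ccccc23)c(OC)c1OC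
F12 | step 6 | tert-butyl 5-bromo-3-[2,3,5,6-tetramethoxy-4-(1-triisopropylsilylindol-3-yl)phenyl]indole-1-carboxylate | COc1c(OC)c(-c2cn(C(=O)OC(C)(C)C)c3ccc(Br)cc23)c(OC)c(OC)c1-c1cn([Si](C(C)C)(C(C)C)C(C)C)c2ccccc12
F13 | step 2 | 2,3,5,6-tetramethoxybenzaldehyde | O=Cc1c(OC)c(OC)cc(OC)c1OC
F14 | step 2 | 3-(2-methoxyethenyl)-1,2,4,5-tetramethoxybenzene, E shown, either geometry serves | CO/C=C/c1c(OC)c(OC)cc(OC)c1OC
A1 | alternative 1 | 4-hydroxy-3-methoxy-4-[2-methoxy-1-(1-triisopropylsilylindol-3-yl)ethenyl]-2-(5-prenyl-1-triisopropylsilylindol-3-yl)cyclobut-2-en-1-one, racemic, alkene geometry left open | COC=C(c1cn([Si](C(C)C)(C(C)C)C(C)C)c2ccccc12)C1(O)C(OC)=C(c2cn([Si](C(C)C)(C(C)C)C(C)C)c3ccc(CC=C(C)C)cc23)C1=O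
A2 | alternative 1 | 3,6-dimethoxy-2-(1-triisopropylsilylindol-3-yl)-5-(5-prenyl-1-triisopropylsilylindol-3-yl)benzene-1,4-diol | Oc1c(-c2cn([Si](C(C)C)(C(C)C)C(C)C)c3ccc(CC=C(C)C)cc23)c(OC)c(O)c(-c2cn([Si](C(C)C)(C(C)C)C(C)C)c3ccccc23)c1OC
A3 | alternative 2 | 2,4,5-trimethoxyphenyl 3-bromo-1-tosylindole-2-carboxylate | COc1cc(OC)c(OC(=O)c2c(Br)c3ccccc3n2S(=O)(=O)c2ccc(C)cc2)cc1OC
A4 | alternative 2 | 1,2,4-trimethoxy-7-tosylchromeno[3,4-b]indol-6(7H)-one | COc1cc(OC)c2OC(=O)c3c(-c2c1OC)c1ccccc1n3S(=O)(=O)c1ccc(C)cc1
A5 | alternative 3 | 2-iodo-4-(3-methylbut-2-enyl)aniline | Nc1ccc(CC=C(C)C)cc1I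
A6 | alternative 3 | 3-[2,3,5,6-tetramethoxy-4-(trimethylsilylethynyl)phenyl]-1-(triisopropylsilyl)indole | C[Si](C)(C)C#Cc1c(OC)c(OC)c(-c2cn([Si](C(C)C)(C(C)C)C(C)C)c3ccccc23)c(OC)c1OC
A7 | alternative 3 | 3-[2,3,5,6-tetramethoxy-4-(1-triisopropylsilylindol-3-yl)phenyl]-5-prenyl-2-trimethylsilyl-1H-indole | C[Si](C)(C)c1[nH]c2ccc(CC=C(C)C)cc2c1-c1c(OC)c(OC)c(-c2cn([Si](C(C)C)(C(C)C)C(C)C)c3ccccc23)c(OC)c1OC
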